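**Assumption (one line):** rotation about the C4–C1′ bond is taken to be fast at room temperature, so C4 is the only stereogenic element to control; by CIP analysis of the target SMILES it is (R) (C4a > C1′ > C3 > H).

Locants: tetralone C1–C8a (ring A aromatic, ring B ketone ring), naphthyl C1′–C8a′ (ring C hydroxyl ring, ring D methoxy ring). Spiro-ketal names carry their own locants.

## Structural features

The target is a 4-aryl-1-tetralone. Ring A is a catechol (C7–OH, C8–OH) fused to the cyclohexanone ring B, whose C1 carbonyl lies peri to C8–OH. C4 carries, through one C4–C1′ bond, a naphthalene made of ring C (C4′–OH, para to C1′) and ring D (C8′–OMe, peri to C1′).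

C4 is the only stereocentre, a diarylmethine with no neighbouring stereocentre to relay from. It lies γ to the ketone, so neither enolate nor conjugate-addition chemistry of the tetralone can set it directly.

The C4–C1′ bond is crowded, because C1′ is flanked by the peri methoxy group; a direct aryl–alkyl coupling at C1′ is therefore unattractive.

The catechol and the naphthol oxidise easily to quinones, and the aryl ketone can be over-reduced at its benzylic carbon. The C4–H bond is doubly benzylic and para to oxygen on both aryl rings, so strong acid or oxidants threaten the stereocentre. The single methyl ether must survive, so the other three phenols cannot be carried as methyl ethers.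

The real difficulties are regiochemical and stereochemical. Ring A needs 7,8-dioxygenation relative to C1, whereas a Friedel–Crafts closure of a 4-(3,4-dialkoxyphenyl)butanoic acid would place the oxygens at C6 and C7. The naphthalene needs the 1′,4′,8′-pattern, and the stereocentre is isolated.

The key step exploits the fact that in ring C the hydroxyl carbon C4′ sits on C4a′ and the C4-bearing carbon C1′ on C8a′. These are two ortho positions of ring D, so an ester carbon and a benzylic carbon on neighbouring ring-D atoms need only the two-carbon bridge C2′–C3′ to become ring C.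

## Logic of the disconnections

**19 ⇒ 18 ⇒ 17.** The two O–CH2Ph bonds at C7 and C8 and the two C1–O bonds of the dioxolane are put back. Benzyl is the only phenol protection that can be removed without touching C8′–OMe, and the ketal hides the enolisable ketone from strong base. The forward steps must be mild acid (C4 is acid-sensitive) and neutral hydrogenolysis that spares the aryl ketone.

**17 ⇒ 14 + 15.** Ring C is cut at C1′–C2′ and C3′–C4′. This removes the whole naphthalene and leaves a simple benzoate whose ester carbon is C4′ and whose benzylic methylene is C1′, while 15 supplies C2′–C3′ as an acetylene equivalent. The crowded C4–C1′ bond is then an ordinary sp3–sp3 bond made earlier. The forward step demands deprotonation only at C1′ and a ketone that is masked.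

**14 ⇒ 13.** The C4–H and C3–H bonds are removed to give the endocyclic C3=C4 alkene. The single stereocentre then becomes a face-selection problem on a cyclic trisubstituted alkene with no E/Z ambiguity. The forward hydrogenation must be enantioselective without a directing group and must not ionise the homoallylic ketal.

**13 ⇒ 9 + 12 (12 ⇐ 11 ⇐ 10).** The C4–C1′H2 bond is cut between an alkenyl triflate and a benzylzinc reagent. The molecule divides into a ring A/B piece and a ring D piece of similar size, and the ring D piece comes from 10 in one bromination. The forward coupling needs an organometallic that tolerates the ortho ester, hence zinc.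

**9 ⇒ 8 ⇒ 7.** The C4–O triflate bond returns the C4 ketone, and adding back the C2=C3 unsaturation gives a quinone monoketal. This differentiates the two carbonyl carbons of ring B completely: C1 is ketal, C4 is ketone. The forward steps need a conjugate C=C reduction that spares benzyl ethers and a regiodefined enolisation, which is automatic because C3 is the only α-methylene.

**7 ⇒ 6.** Both C1–O ketal bonds are cut, leading to a 1-naphthol whose hydroxyl carbon is C4 and whose free para position is C1. Oxidative dearomatisation places the ketal para to the hydroxyl, that is at the carbonyl peri to C8–O, which an ordinary ketalisation of the dione would leave untouched. The forward step demands para rather than ortho attack of the glycol.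

**6 ⇒ 4 (through 5).** The C4–C4a bond of ring B is cut, giving an arylbutenoic acid. Ring closure can occur only at the one free ortho position of the aryl ring, so the 7,8-pattern of ring A is fixed by construction and not by directing effects. A veratrole-type arylbutanoic acid would give the 6,7-pattern and methyl ethers that cannot be told apart from C8′–OMe.

**4 ⇒ 2 + 3; 2 ⇒ 1.** The C1=C2 alkene is cut by a Wittig disconnection, so C1 comes from the aldehyde carbon and C2–C4 from 3. The two O–benzyl bonds lead back to 1, which already holds both ring A oxygens in the right places.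

## Other disconnections considered

**Alternative 1:** The cut is C1′–C8a′ and C4′–C4a′, so ring D arrives as an aryne and ring C from a furan. In the forward sense the aryne released by fluoride from the silyl triflate A2 would add across the furan of the enantiopure furyl tetralone A1. This would give the oxygen-bridged cycloadduct A3, and acid would then open the bridge at the tertiary benzylic carbon to the naphthol.
- In its favour: it is convergent and runs under mild, nearly neutral conditions. The ketone of A1 needs no ketal during the key step, which is a real advantage over the chosen plan. Both bridgehead diastereomers of A3 converge.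
- Against it: A1 and the unsymmetrical aryne can combine in two orientations. The required one puts the methoxy group peri to the fully substituted bridgehead, the more crowded arrangement, so a mixture of regioisomeric naphthols must be expected. A1 also still needs its C4 stereocentre, most plausibly by the same triflate–coupling–hydrogenation sequence, with a furan to complicate it.
- Comparison: step economy is about equal. The chosen plan is superior on regiochemistry, because the methoxy and ester positions are fixed in 10. Alternative 1 is superior on functional-group tolerance in the key step.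

**Alternative 2:** The cut is a one-carbon ring contraction of ring B. In the forward sense the bromomethyl keto ester A4 would give, with Bu3SnH and a radical initiator, a primary radical that attacks the C1 carbonyl and fragments to the ring-expanded keto ester A5.
- In its favour: in A4 the future C4 lies β to the carbonyl, where asymmetric conjugate arylation is mature methodology. This is a better-precedented way to set the stereocentre than hydrogenation of an unfunctionalised alkene. Radical conditions are neutral.
- Against it: the step only inserts one CH2 and builds none of the hard features. The crowded C4–C1′ bond would have to be made by adding a peri-substituted naphthyl nucleophile, which is likely to be sluggish. A5 keeps a superfluous ester at C3 in a 1,4-relationship to the ketone, so it cannot leave by simple decarboxylation and needs hydrolysis plus a radical decarboxylation. Direct reduction of the primary radical competes with ring expansion, and tin residues are a burden.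
- Comparison: roughly four operations (ester on, bromomethyl on, expansion, ester off) serve one carbon, so step economy is worse. Alternative 2 is equal or better only on the precedent for the stereocentre.

**Alternative 3:** The cut is C4a–C8a and C7–C8, so ring A comes from a furan and ring B closes in the same event. In the forward sense the furan ynone A6 would undergo intramolecular Diels–Alder addition on heating, with Me2AlCl if needed. The oxygen bridge would then open to the bromo phenol A7, with the furan oxygen ending at C7.
- In its favour: two rings form in one step. The C7 oxygen is placed unambiguously, so the ring A regiochemistry problem is solved more directly than by the naphthol oxidation of the chosen plan. No ketal is needed.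
- Against it: the tether closes a six-membered ring, which is entropically less favourable for furan cycloadditions than a five-membered one, and the addition is reversible. The C4 centre of A6 is a furfuryl, naphthylmethyl carbon that can ionise under Lewis acid, so configurational integrity is at risk. A7 still needs C8–Br turned into C8–OH at a position flanked by a phenol and the peri carbonyl, which adds protection and hydroxylation steps. Making A6 as a single enantiomer requires the same crowded C4–C1′ bond to be formed asymmetrically.
- Comparison: Alternative 3 is the stronger in bond economy of the key step itself. The chosen plan is the stronger on overall step count, on the safety of the stereocentre and on the end-game.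

Key step: step 10

## Route

Step 1
Reactants: 1 2,3-dihydroxybenzaldehyde
Product: 2 2,3-bis(benzyloxy)benzaldehyde
Conditions: BnBr (2.3 equiv), K2CO3, DMF, 60 °C
Reagents that add atoms: benzyl bromide, BrCc1ccccc1
Why: Williamson ether synthesis on both phenols; benzyl ethers survive strong base, organozinc and trivalent-iodine reagents and homogeneous hydrogenation, and leave at the end by neutral hydrogenolysis without touching the methyl ether.

Step 2
Reactants: 2 2,3-bis(benzyloxy)benzaldehyde; 3 (2-carboxyethyl)triphenylphosphonium bromide
Product: 4 (E)-4-[2,3-bis(benzyloxy)phenyl]but-3-enoic acid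
Conditions: 3 (1.2 equiv), NaHMDS (2.4 equiv), THF, −78 °C → rt; aq. HCl work-up
Reagents that add atoms: none
Why: Wittig olefination with the carboxylate-bearing ylide gives the β,γ-unsaturated acid, mainly E; the geometry is of no consequence because it equilibrates under the conditions of step 3.

Step 3
Reactants: 4 (E)-4-[2,3-bis(benzyloxy)phenyl]but-3-enoic acid
Product: 6 5,6-bis(benzyloxy)naphthalen-1-ol, via acetate 5 (not isolated)
Conditions: Ac2O, NaOAc, 140 °C; evaporate; then K2CO3 (cat.), MeOH (degassed), 0 °C → rt
Reagents that add atoms: none
Why: The mixed anhydride (or the vinylketene derived from it) acylates the only free ortho position of the ring in an intramolecular Friedel–Crafts-type benzannulation, and the resulting naphthol is trapped as its acetate, which mild methanolysis cleaves; regiochemistry is fixed because the other ortho carbon bears a benzyloxy group.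

Step 4
Reactants: 6 5,6-bis(benzyloxy)naphthalen-1-ol
Product: 7 7′,8′-bis(benzyloxy)-4′H-spiro[[1,3]dioxolane-2,1′-naphthalen]-4′-one
Conditions: PhI(OAc)2 (2.1 equiv), HOCH2CH2OH (10 equiv), MeCN, 0 °C → rt
Reagents that add atoms: ethylene glycol, OCCO
Why: Oxidative dearomatisation of a para-unsubstituted 1-naphthol: the phenoxenium ion is trapped by glycol at the para carbon, the ring rearomatises, and a second oxidation with intramolecular capture closes the spiro-dioxolane. The ketal thus lands para to the original hydroxyl, at the carbon peri to the benzyloxy group, which is the future C1.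

Step 5
Reactants: 7 7′,8′-bis(benzyloxy)-4′H-spiro[[1,3]dioxolane-2,1′-naphthalen]-4′-one
Product: 8 7′,8′-bis(benzyloxy)-2′,3′-dihydro-4′H-spiro[[1,3]dioxolane-2,1′-naphthalen]-4′-one
Conditions: H2 (1 atm), Pd/C (5 mol %), Ph2S (0.01 equiv), EtOAc, rt
Reagents that add atoms: none
Why: Chemoselective heterogeneous hydrogenation of the enone C=C; the sulfide-moderated Pd/C catalyst should leave aryl benzyl ethers, the aryl ketone and the benzylic ketal untouched.

Step 6
Reactants: 8 7′,8′-bis(benzyloxy)-2′,3′-dihydro-4′H-spiro[[1,3]dioxolane-2,1′-naphthalen]-4′-one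
Product: 9 7′,8′-bis(benzyloxy)-2′H-spiro[[1,3]dioxolane-2,1′-naphthalen]-4′-yl trifluoromethanesulfonate
Conditions: KHMDS (1.2 equiv), PhNTf2 (1.2 equiv), THF, −78 °C; aq. NH4Cl
Reagents that add atoms: N-phenylbis(trifluoromethanesulfonimide), O=S(=O)(N(c1ccccc1)S(=O)(=O)C(F)(F)F)C(F)(F)F
Why: Enolate O-triflation; C3 is the only α-methylene, so the alkenyl triflate is regiodefined, and the ketal is too far from the enolate carbon for β-elimination.

Step 7
Reactants: 10 methyl 3-methoxy-2-methylbenzoate
Product: 11 methyl 2-(bromomethyl)-3-methoxybenzoate
Conditions: NBS (1.05 equiv), AIBN (cat.), PhCF3, 85 °C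
Reagents that add atoms: N-bromosuccinimide, O=C1CCC(=O)N1Br
Why: Wohl–Ziegler radical bromination of the only benzylic C–H site; radical conditions in a non-polar solvent disfavour ring bromination.

Step 8
Reactants: 11 methyl 2-(bromomethyl)-3-methoxybenzoate; 9 7′,8′-bis(benzyloxy)-2′H-spiro[[1,3]dioxolane-2,1′-naphthalen]-4′-yl trifluoromethanesulfonate
Product: 13 methyl 2-{[7′,8′-bis(benzyloxy)-2′H-spiro[[1,3]dioxolane-2,1′-naphthalen]-4′-yl]methyl}-3-methoxybenzoate, via benzylzinc bromide 12 (not isolated)
Conditions: Zn dust (1.5 equiv), LiCl (1.5 equiv), THF, 25 °C; then 9, Pd(OAc)2 (2 mol %), SPhos (4 mol %), THF, 25 → 40 °C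
Reagents that add atoms: none
Why: LiCl-assisted zinc insertion gives a benzylzinc bromide that tolerates the ortho ester, and Negishi coupling with the alkenyl triflate forms the C4–C1′ bond; the alkene is placed endocyclic (C3=C4) as a single isomer, which removes the E/Z problem of a benzylidene made by olefination of the ketone.

Step 9
Reactants: 13 methyl 2-{[7′,8′-bis(benzyloxy)-2′H-spiro[[1,3]dioxolane-2,1′-naphthalen]-4′-yl]methyl}-3-methoxybenzoate
Product: 14 methyl 2-{[(4′R)-7′,8′-bis(benzyloxy)-3′,4′-dihydro-2′H-spiro[[1,3]dioxolane-2,1′-naphthalen]-4′-yl]methyl}-3-methoxybenzoate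
Conditions: [Ir(cod)Cl]2 (1 mol %), chiral phosphine–oxazoline (P,N) ligand of the PHOX type (2.2 mol %), NaB[3,5-(CF3)2C6H3]4, K3PO4 (solid), H2 (50 bar), CH2Cl2, 25 °C
Reagents that add atoms: none
Why: Iridium-catalysed asymmetric hydrogenation of an unfunctionalised trisubstituted alkene of the 1-substituted 3,4-dihydronaphthalene class; the chiral P,N pocket selects the alkene face, and the ligand antipode is chosen by the quadrant model so that hydrogen is delivered to the Re face of C4 (C4a > C3 > C1′H2), which gives (R). The catalyst does not cleave benzyl ethers, and the solid base is there to buffer acid from the iridium hydrides and protect the ketal.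

Step 10
Reactants: 14 methyl 2-{[(4′R)-7′,8′-bis(benzyloxy)-3′,4′-dihydro-2′H-spiro[[1,3]dioxolane-2,1′-naphthalen]-4′-yl]methyl}-3-methoxybenzoate; 15 phenyl vinyl sulfoxide
Product: 17 4-[(4′R)-7′,8′-bis(benzyloxy)-3′,4′-dihydro-2′H-spiro[[1,3]dioxolane-2,1′-naphthalen]-4′-yl]-5-methoxynaphthalen-1-ol, via keto sulfoxide 16 (not isolated)
Conditions: LDA (1.3 equiv), THF, −78 °C; 15 (1.3 equiv), −78 → 0 °C; aq. NH4Cl; crude 16 in toluene, NaHCO3, 100 °C
Reagents that add atoms: none
Why: LDA removes a proton from the C1′ methylene, which the ortho ester acidifies as a vinylogous α-position, and the resulting ortho-quinodimethane enolate adds to the β-carbon of 15 to form C1′–C2′. The α-sulfinyl carbanion at C3′ then attacks the ester carbonyl (C3′–C4′) in a Dieckmann-type 6-exo-trig closure of ring C, expelling methoxide, which deprotonates the β-keto sulfoxide so that no excess amide base is left to attack 15. After protonation, thermal syn elimination of benzenesulfenic acid across C2′–C3′ gives a naphthalen-1(4H)-one that tautomerises to the naphthol, so 15 serves as an acetylene equivalent. This is the Staunton–Weinreb Michael–Dieckmann annulation of an ortho-toluate anion. No stereocentre is created that survives, since C1′, C3′ and sulfur are all erased on aromatisation, and C4 is untouched because its hydrogen is not activated by any carbonyl group. The step needs deprotonation at C1′ only, which is secured by the ester activation, by the ketal masking the ketone and by the low acidity of C4–H, C2–H and the OCH2Ph hydrogens towards LDA at −78 °C. The regiochemistry of the naphthol (hydroxyl at C4′, methoxy at C8′) is fixed by the positions of ester and methoxy group on ring D.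

Step 11
Reactants: 17 4-[(4′R)-7′,8′-bis(benzyloxy)-3′,4′-dihydro-2′H-spiro[[1,3]dioxolane-2,1′-naphthalen]-4′-yl]-5-methoxynaphthalen-1-ol
Product: 18 (4R)-7,8-bis(benzyloxy)-4-(4-hydroxy-8-methoxynaphthalen-1-yl)-3,4-dihydronaphthalen-1(2H)-one
Conditions: 1 M HCl (aq), THF, 0 °C → rt
Reagents that add atoms: water, O
Why: Acid-catalysed hydrolysis of an aryl ketone dioxolane, which is fast under dilute acid; benzyl and methyl ethers are stable, and C4 is not α to the carbonyl, so it cannot epimerise by enolisation.

Step 12
Reactants: 18 (4R)-7,8-bis(benzyloxy)-4-(4-hydroxy-8-methoxynaphthalen-1-yl)-3,4-dihydronaphthalen-1(2H)-one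
Product: 19 (4R)-7,8-dihydroxy-4-(4-hydroxy-8-methoxynaphthalen-1-yl)-3,4-dihydronaphthalen-1(2H)-one
Conditions: H2 (1 atm), Pd/C (10 wt %), EtOAc, rt; filtration under argon
Reagents that add atoms: none
Why: Hydrogenolysis of the two aryl benzyl ethers; under neutral, aprotic conditions at one atmosphere the electron-rich aryl ketone, the methyl ether and the C4–C bonds should be left intact.

## Compound list

1 | 2,3-dihydroxybenzaldehyde | O=Cc1cccc(O)c1O | starting material
2 | 2,3-bis(benzyloxy)benzaldehyde | O=Cc1cccc(OCc2ccccc2)c1OCc1ccccc1 | intermediate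
3 | (2-carboxyethyl)triphenylphosphonium bromide | OC(=O)CC[P+](c1ccccc1)(c1ccccc1)c1ccccc1.[Br-] | starting material
4 | (E)-4-[2,3-bis(benzyloxy)phenyl]but-3-enoic acid | OC(=O)C/C=C/c1cccc(OCc2ccccc2)c1OCc1ccccc1 | intermediate
5 | 5,6-bis(benzyloxy)naphthalen-1-yl acetate | CC(=O)Oc1cccc2c(OCc3ccccc3)c(OCc3ccccc3)ccc12 | intermediate (not isolated)
6 | 5,6-bis(benzyloxy)naphthalen-1-ol | Oc1cccc2c(OCc3ccccc3)c(OCc3ccccc3)ccc12 | intermediate
7 | 7′,8′-bis(benzyloxy)-4′H-spiro[[1,3]dioxolane-2,1′-naphthalen]-4′-one | O=C1C=CC2(OCCO2)c3c1ccc(OCc1ccccc1)c3OCc1ccccc1 | intermediate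
8 | 7′,8′-bis(benzyloxy)-2′,3′-dihydro-4′H-spiro[[1,3]dioxolane-2,1′-naphthalen]-4′-one | O=C1CCC2(OCCO2)c3c1ccc(OCc1ccccc1)c3OCc1ccccc1 | intermediate
9 | 7′,8′-bis(benzyloxy)-2′H-spiro[[1,3]dioxolane-2,1′-naphthalen]-4′-yl trifluoromethanesulfonate | FC(F)(F)S(=O)(=O)OC1=CCC2(OCCO2)c3c1ccc(OCc1ccccc1)c3OCc1ccccc1 | intermediate
10 | methyl 3-methoxy-2-methylbenzoate | COC(=O)c1cccc(OC)c1C | starting material
11 | methyl 2-(bromomethyl)-3-methoxybenzoate | COC(=O)c1cccc(OC)c1CBr | intermediate
12 | [2-methoxy-6-(methoxycarbonyl)benzyl]zinc bromide | COC(=O)c1cccc(OC)c1C[Zn]Br | intermediate (not isolated)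
13 | methyl 2-{[7′,8′-bis(benzyloxy)-2′H-spiro[[1,3]dioxolane-2,1′-naphthalen]-4′-yl]methyl}-3-methoxybenzoate | COC(=O)c1cccc(OC)c1CC1=CCC2(OCCO2)c3c1ccc(OCc1ccccc1)c3OCc1ccccc1 | intermediate
14 | methyl 2-{[(4′R)-7′,8′-bis(benzyloxy)-3′,4′-dihydro-2′H-spiro[[1,3]dioxolane-2,1′-naphthalen]-4′-yl]methyl}-3-methoxybenzoate | COC(=O)c1cccc(OC)c1C[C@H]1CCC2(OCCO2)c3c1ccc(OCc1ccccc1)c3OCc1ccccc1 | intermediate (key-step precursor)
15 | phenyl vinyl sulfoxide (racemic at sulfur) | C=CS(=O)c1ccccc1 | starting material
16 | 4-[(4′R)-7′,8′-bis(benzyloxy)-3′,4′-dihydro-2′H-spiro[[1,3]dioxolane-2,1′-naphthalen]-4′-yl]-5-methoxy-2-(phenylsulfinyl)-3,4-dihydronaphthalen-1(2H)-one (mixture at C2, C4 and sulfur of ring C) | COc1cccc2C(=O)C(S(=O)c3ccccc3)CC([C@H]3CCC4(OCCO4)c4c3ccc(OCc3ccccc3)c4OCc3ccccc3)c12 | intermediate (not isolated)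
17 | 4-[(4′R)-7′,8′-bis(benzyloxy)-3′,4′-dihydro-2′H-spiro[[1,3]dioxolane-2,1′-naphthalen]-4′-yl]-5-methoxynaphthalen-1-ol | COc1cccc2c(O)ccc([C@H]3CCC4(OCCO4)c4c3ccc(OCc3ccccc3)c4OCc3ccccc3)c12 | intermediate (key-step product)
18 | (4R)-7,8-bis(benzyloxy)-4-(4-hydroxy-8-methoxynaphthalen-1-yl)-3,4-dihydronaphthalen-1(2H)-one | COc1cccc2c(O)ccc([C@H]3CCC(=O)c4c3ccc(OCc3ccccc3)c4OCc3ccccc3)c12 | intermediate
19 | (4R)-7,8-dihydroxy-4-(4-hydroxy-8-methoxynaphthalen-1-yl)-3,4-dihydronaphthalen-1(2H)-one | COc1cccc2c(O)ccc([C@H]3CCC(=O)c4c3ccc(O)c4O)c12 | target

## Step count and risk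

Total step count: 12. Longest linear sequence: 11 steps (steps 1–6 and 8–12, from 1); step 7 is a one-step branch that joins at step 8.

Least certain steps:

**Step 10 (key step).** The C1′ methylene of 14 is flanked by two ortho substituents and carries a bulky tetralinyl group, so anion formation may be slow. Conjugate addition of this crowded anion to the modestly electrophilic vinyl sulfoxide may be outrun by proton transfer or by attack of the amide base on the ester. During the thermal elimination the sulfenic acid may sulfenylate the electron-rich naphthol. The fallback sets out from 14 and splits the annulation into isolable stages with a stronger acceptor. The anion of 14 is added to methyl acrylate, and Michael–Dieckmann closure should give the ring-C β-keto ester methyl 4-[(4′R)-7′,8′-bis(benzyloxy)-3′,4′-dihydro-2′H-spiro[[1,3]dioxolane-2,1′-naphthalen]-4′-yl]-5-methoxy-1-oxo-1,2,3,4-tetrahydronaphthalene-2-carboxylate F1. Krapcho dealkoxycarbonylation (LiCl, wet DMSO, 140 °C) should give the ring-C tetralone 4-[(4′R)-7′,8′-bis(benzyloxy)-3′,4′-dihydro-2′H-spiro[[1,3]dioxolane-2,1′-naphthalen]-4′-yl]-5-methoxy-3,4-dihydronaphthalen-1(2H)-one F2. α-Sulfinylation of its enolate (LDA, 2 equiv; methyl benzenesulfinate) rejoins the route at 16, which eliminates to 17 on warming.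

**Step 9.** Ionisation of the homoallylic ketal by the acidic iridium hydrides, followed by loss of a C2 proton, would aromatise ring B to a naphthyl ether. Face selection may also be poor with the large di-ortho-substituted benzyl group. The fallback sets out from 13 and gives up catalytic induction. Neutral heterogeneous hydrogenation (H2, Pd/C, Ph2S, EtOAc) should give racemic methyl 2-{[7′,8′-bis(benzyloxy)-3′,4′-dihydro-2′H-spiro[[1,3]dioxolane-2,1′-naphthalen]-4′-yl]methyl}-3-methoxybenzoate F3. Preparative chromatography on a chiral stationary phase then returns the route at 14 and removes the (4′S) enantiomer F4.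

**Step 4.** The peri benzyloxy group crowds the para carbon, so the glycol may add ortho, or over-oxidation to the quinone may compete. The fallback sets out from 6 and separates oxidation from glycol installation. Oxidation with PhI(OAc)2 in methanol, where the small nucleophile is the solvent, should give 5,6-bis(benzyloxy)-4,4-dimethoxynaphthalen-1(4H)-one F5. Acid-catalysed ketal exchange with ethylene glycol (PPTS, benzene, removal of methanol) returns the route at 7.

**Step 8.** Wurtz-type homocoupling during zinc insertion, protodezincation, or Lewis-acid-assisted loss of the ketal from the product may erode the coupling. The fallback sets out from 9 and reverses the polarity of the partners. Miyaura borylation (B2pin2, PdCl2(dppf), KOAc, dioxane) should give the alkenyl boronate 2-[7′,8′-bis(benzyloxy)-2′H-spiro[[1,3]dioxolane-2,1′-naphthalen]-4′-yl]-4,4,5,5-tetramethyl-1,3,2-dioxaborolane F6. Suzuki coupling with the benzyl bromide 11 under basic conditions (Pd(PPh3)4, K2CO3, aqueous dioxane) returns the route at 13.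

**Step 12.** Over-reduction of the aryl ketone at its benzylic carbon, incomplete cleavage of the hindered C8 ether, or air oxidation of the catechol during isolation may occur. The fallback sets out from 17 and changes the order of deprotection. Hydrogenolysis is run first, while the ketal still masks the carbonyl, and should give 4-[(4′R)-7′,8′-dihydroxy-3′,4′-dihydro-2′H-spiro[[1,3]dioxolane-2,1′-naphthalen]-4′-yl]-5-methoxynaphthalen-1-ol F7. Mild aqueous acid under argon then returns the route at 19.

## Further compounds

F1 | step 10 | methyl 4-[(4′R)-7′,8′-bis(benzyloxy)-3′,4′-dihydro-2′H-spiro[[1,3]dioxolane-2,1′-naphthalen]-4′-yl]-5-methoxy-1-oxo-1,2,3,4-tetrahydronaphthalene-2-carboxylate | COc1cccc2C(=O)C(C(=O)OC)CC([C@H]3CCC4(OCCO4)c4c3ccc(OCc3ccccc3)c4OCc3ccccc3)c12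
F2 | step 10 | 4-[(4′R)-7′,8′-bis(benzyloxy)-3′,4′-dihydro-2′H-spiro[[1,3]dioxolane-2,1′-naphthalen]-4′-yl]-5-methoxy-3,4-dihydronaphthalen-1(2H)-one | COc1cccc2C(=O)CCC([C@H]3CCC4(OCCO4)c4c3ccc(OCc3ccccc3)c4OCc3ccccc3)c12
F3 | step 9 | racemic methyl 2-{[7′,8′-bis(benzyloxy)-3′,4′-dihydro-2′H-spiro[[1,3]dioxolane-2,1′-naphthalen]-4′-yl]methyl}-3-methoxybenzoate | COC(=O)c1cccc(OC)c1CC1CCC2(OCCO2)c3c1ccc(OCc1ccccc1)c3OCc1ccccc1
F4 | step 9 | methyl 2-{[(4′S)-7′,8′-bis(benzyloxy)-3′,4′-dihydro-2′H-spiro[[1,3]dioxolane-2,1′-naphthalen]-4′-yl]methyl}-3-methoxybenzoate | COC(=O)c1cccc(OC)c1C[C@@H]1CCC2(OCCO2)c3c1ccc(OCc1ccccc1)c3OCc1ccccc1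
F5 | step 4 | 5,6-bis(benzyloxy)-4,4-dimethoxynaphthalen-1(4H)-one | COC1(OC)C=CC(=O)c2ccc(OCc3ccccc3)c(OCc3ccccc3)c12
F6 | step 8 | 2-[7′,8′-bis(benzyloxy)-2′H-spiro[[1,3]dioxolane-2,1′-naphthalen]-4′-yl]-4,4,5,5-tetramethyl-1,3,2-dioxaborolane | CC1(C)OB(OC1(C)C)C1=CCC2(OCCO2)c3c1ccc(OCc1ccccc1)c3OCc1ccccc1
F7 | step 12 | 4-[(4′R)-7′,8′-dihydroxy-3′,4′-dihydro-2′H-spiro[[1,3]dioxolane-2,1′-naphthalen]-4′-yl]-5-methoxynaphthalen-1-ol | COc1cccc2c(O)ccc([C@H]3CCC4(OCCO4)c4c3ccc(O)c4O)c12
A1 | alternative 1 | 7,8-bis(benzyloxy)-4-(furan-2-yl)-3,4-dihydronaphthalen-1(2H)-one, single enantiomer | c1coc(c1)[C@H]1CCC(=O)c2c1ccc(OCc1ccccc1)c2OCc1ccccc1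
A2 | alternative 1 | 3-methoxy-2-(trimethylsilyl)phenyl trifluoromethanesulfonate | COc1cccc(OS(=O)(=O)C(F)(F)F)c1[Si](C)(C)C
A3 | alternative 1 | 1,4-epoxy-1,4-dihydronaphthalene cycloadduct bearing the tetralone at the bridgehead peri to the methoxy group (both bridgehead diastereomers) | COc1cccc2C3C=CC(O3)([C@H]3CCC(=O)c4c3ccc(OCc3ccccc3)c4OCc3ccccc3)c12
A4 | alternative 2 | methyl 3-[4-(benzyloxy)-8-methoxynaphthalen-1-yl]-6,7-bis(benzyloxy)-2-(bromomethyl)-1-oxoindane-2-carboxylate (C3 as drawn, C2 undefined) | COc1cccc2c(OCc3ccccc3)ccc([C@H]3C(CBr)(C(=O)OC)C(=O)c4c3ccc(OCc3ccccc3)c4OCc3ccccc3)c12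
A5 | alternative 2 | methyl 1-[4-(benzyloxy)-8-methoxynaphthalen-1-yl]-5,6-bis(benzyloxy)-4-oxo-1,2,3,4-tetrahydronaphthalene-2-carboxylate (aryl-bearing carbon as drawn, ester carbon undefined) | COc1cccc2c(OCc3ccccc3)ccc([C@H]3C(C(=O)OC)CC(=O)c4c3ccc(OCc3ccccc3)c4OCc3ccccc3)c12
A6 | alternative 3 | 6-[4-(benzyloxy)-8-methoxynaphthalen-1-yl]-1-bromo-6-(furan-2-yl)hex-1-yn-3-one, single enantiomer | COc1cccc2c(OCc3ccccc3)ccc([C@@H](CCC(=O)C#CBr)c3ccco3)c12
A7 | alternative 3 | 4-[4-(benzyloxy)-8-methoxynaphthalen-1-yl]-8-bromo-7-hydroxy-3,4-dihydronaphthalen-1(2H)-one, single enantiomer | COc1cccc2c(OCc3ccccc3)ccc([C@H]3CCC(=O)c4c3ccc(O)c4Br)c12
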